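**Retrosynthetic overview**
1. The target is a 5,5'-biaryl of two chromanol acids with opposite C2 configuration; the biaryl bond is cut last, to a 5-bromochroman and the 5-boryl chroman of opposite configuration (Suzuki coupling).
2. Both partners come from one racemic 5-bromochroman ester by resolution, so both enantiomers are used.
3. The chroman is built by the key intermolecular aldol (Kabbe) condensation of 2',5'-dihydroxy-3'-methylacetophenone with ethyl levulinate (C2–C3 bond, then oxa-Michael ring closure), followed by removal of C4=O.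
4. After coupling, both side chains are grown together: ester → aldehyde → isopropenyl carbinol → Johnson–Claisen (6E) → aldehyde → Still–Gennari (2Z) → deprotection.
5. Ring order: benzene rings are bought, the two dihydropyran rings form in the Kabbe step, and the biaryl bond joins the two bicycles afterwards.

Assumption: the SMILES fixes the two carbon stereocentres (one 2R, one 2S) but not the biaryl axis, so the route delivers the (2R,2'S) compound with the axis uncontrolled (its two axial forms are mirror images and form about 1:1).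

Descriptor note: in compounds 10–17 the side chain outranks ring carbon C3 at C2, so the half that is 2S in the target is named 2R there; nothing changes in space.

**Step 1**
Reactants: 1 1-(2-hydroxy-3-methylphenyl)ethanone (2'-hydroxy-3'-methylacetophenone)
Product: 3 1-(2,5-dihydroxy-3-methylphenyl)ethanone, via aryl sulfate potassium salt 2 (not isolated)
Conditions: K2S2O8, aq KOH, 0–20 °C, 24 h; then HCl, 90 °C
Reagents that add atoms: potassium peroxodisulfate, [K+].[K+].[O-]S(=O)(=O)OOS(=O)(=O)[O-]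
Why: Elbs persulfate oxidation; the phenoxide is attacked at its only free ortho/para position (para to OH) and acid hydrolysis of the sulfate gives the hydroquinone, with no stereocentre involved.

**Step 2**
Reactants: 3 1-(2,5-dihydroxy-3-methylphenyl)ethanone; 4 ethyl levulinate (ethyl 4-oxopentanoate)
Product: 6 rac-ethyl 3-(6-hydroxy-2,8-dimethyl-4-oxochroman-2-yl)propanoate, via open-chain aryl enone 5 (not isolated)
Conditions: pyrrolidine (1 equiv), EtOH, 3 Å molecular sieves, 45 °C then reflux, under Ar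
Reagents that add atoms: none
Why: Kabbe chromanone synthesis, a pyrrolidine-mediated intermolecular crossed aldol condensation of the acetyl CH3 of 3 with the ketone of 4 followed by oxa-Michael closure by the ortho phenol; the quaternary C2 centre forms without control, which is intended because the target needs one half of each configuration.

**Step 3**
Reactants: 6 rac-ethyl 3-(6-hydroxy-2,8-dimethyl-4-oxochroman-2-yl)propanoate
Product: 7 rac-ethyl 3-(6-hydroxy-2,8-dimethylchroman-2-yl)propanoate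
Conditions: Zn dust, conc. HCl, AcOH, 20 °C
Reagents that add atoms: none
Why: Clemmensen reduction of the electron-rich aryl ketone to CH2 leaves the ester, phenol and aryl ether untouched and does not affect C2.

**Step 4**
Reactants: 7 rac-ethyl 3-(6-hydroxy-2,8-dimethylchroman-2-yl)propanoate
Product: 8 rac-ethyl 3-(5-bromo-6-hydroxy-2,8-dimethylchroman-2-yl)propanoate
Conditions: NBS (1.0 equiv), MeCN, −20 to 0 °C, dark
Reagents that add atoms: N-bromosuccinimide, O=C1CCC(=O)N1Br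
Why: Electrophilic aromatic bromination ortho to the free phenol; of the two ortho sites C5 is expected to be the more nucleophilic in 8-methylchroman-6-ols (bond fixation by the fused pyran ring, the preference shown by δ-tocopherol), and one equivalent at low temperature limits dibromination.

**Step 5**
Reactants: 8 rac-ethyl 3-(5-bromo-6-hydroxy-2,8-dimethylchroman-2-yl)propanoate
Product: 9 rac-ethyl 3-[5-bromo-6-(methoxymethoxy)-2,8-dimethylchroman-2-yl]propanoate
Conditions: MOMCl, i-Pr2NEt, CH2Cl2, 0 °C to rt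
Reagents that add atoms: chloromethyl methyl ether, COCCl
Why: O-Alkylation of the phenol to a methoxymethyl ether gives a small, base- and hydride-stable protecting group that is removed at the end with mild acid.

**Step 6**
Reactants: 9 rac-ethyl 3-[5-bromo-6-(methoxymethoxy)-2,8-dimethylchroman-2-yl]propanoate
Product: 10 ethyl 3-[(2R)-5-bromo-6-(methoxymethoxy)-2,8-dimethylchroman-2-yl]propanoate; 11 ethyl 3-[(2S)-5-bromo-6-(methoxymethoxy)-2,8-dimethylchroman-2-yl]propanoate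
Conditions: preparative chiral SFC, amylose tris(3,5-dimethylphenylcarbamate) phase, CO2/MeOH; both fractions kept (>99% ee)
Reagents that add atoms: none
Why: Resolution by chromatography on a chiral stationary phase separates the two C2 configurations made in step 2 without changing any bond, both enantiomers are used, and the bromine atom lets the absolute configuration be assigned by anomalous-dispersion X-ray diffraction.

**Step 7**
Reactants: 11 ethyl 3-[(2S)-5-bromo-6-(methoxymethoxy)-2,8-dimethylchroman-2-yl]propanoate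
Product: 12 ethyl 3-[(2S)-6-(methoxymethoxy)-2,8-dimethyl-5-(4,4,5,5-tetramethyl-1,3,2-dioxaborolan-2-yl)chroman-2-yl]propanoate
Conditions: pinacolborane, PdCl2(MeCN)2 (2 mol%), SPhos, Et3N, 1,4-dioxane, 90 °C
Reagents that add atoms: pinacolborane, CC1(C)OBOC1(C)C
Why: Palladium-catalysed Miyaura-type borylation with a dialkylbiarylphosphine ligand accepts di-ortho-substituted aryl bromides and tolerates the ester; C2 is untouched.

**Step 8**
Reactants: 10 ethyl 3-[(2R)-5-bromo-6-(methoxymethoxy)-2,8-dimethylchroman-2-yl]propanoate; 12 ethyl 3-[(2S)-6-(methoxymethoxy)-2,8-dimethyl-5-(4,4,5,5-tetramethyl-1,3,2-dioxaborolan-2-yl)chroman-2-yl]propanoate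
Product: 13 diethyl 3,3'-[(2R,2'S)-6,6'-bis(methoxymethoxy)-2,2',8,8'-tetramethyl-5,5'-bichroman-2,2'-diyl]dipropanoate
Conditions: Pd(OAc)2 (5 mol%), SPhos (10 mol%), K3PO4, toluene/H2O 10:1, 100 °C
Reagents that add atoms: none
Why: Suzuki–Miyaura cross-coupling with a bulky electron-rich phosphine can form tetra-ortho-substituted biaryls, and pairing a (2R) bromide with a (2S) boronate fixes the R/S combination by construction; the new axis forms without control.

**Step 9**
Reactants: 13 diethyl 3,3'-[(2R,2'S)-6,6'-bis(methoxymethoxy)-2,2',8,8'-tetramethyl-5,5'-bichroman-2,2'-diyl]dipropanoate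
Product: 14 3,3'-[(2R,2'S)-6,6'-bis(methoxymethoxy)-2,2',8,8'-tetramethyl-5,5'-bichroman-2,2'-diyl]di(propan-1-ol)
Conditions: LiAlH4, THF, 0 °C; then H2O
Reagents that add atoms: none
Why: Hydride reduction of both esters to primary alcohols is clean and avoids the mixtures of a twofold partial reduction.

**Step 10**
Reactants: 14 3,3'-[(2R,2'S)-6,6'-bis(methoxymethoxy)-2,2',8,8'-tetramethyl-5,5'-bichroman-2,2'-diyl]di(propan-1-ol)
Product: 15 3,3'-[(2R,2'S)-6,6'-bis(methoxymethoxy)-2,2',8,8'-tetramethyl-5,5'-bichroman-2,2'-diyl]dipropanal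
Conditions: Dess–Martin periodinane, CH2Cl2, 0 °C to rt
Reagents that add atoms: none
Why: Dess–Martin oxidation stops at the aldehyde and leaves the acetal and the electron-rich arenes alone.

**Step 11**
Reactants: 15 3,3'-[(2R,2'S)-6,6'-bis(methoxymethoxy)-2,2',8,8'-tetramethyl-5,5'-bichroman-2,2'-diyl]dipropanal
Product: 16 5,5'-[(2R,2'S)-6,6'-bis(methoxymethoxy)-2,2',8,8'-tetramethyl-5,5'-bichroman-2,2'-diyl]bis(2-methylpent-1-en-3-ol) (mixture of carbinol epimers)
Conditions: CH2=C(CH3)MgBr (3 equiv), THF, −20 to 0 °C; then H2O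
Reagents that add atoms: isopropenylmagnesium bromide, CC(=C)[Mg]Br
Why: Grignard 1,2-addition to both aldehydes; the new carbinol centres form as mixtures, which is harmless because they become sp2 carbons in step 12.

**Step 12**
Reactants: 16 5,5'-[(2R,2'S)-6,6'-bis(methoxymethoxy)-2,2',8,8'-tetramethyl-5,5'-bichroman-2,2'-diyl]bis(2-methylpent-1-en-3-ol)
Product: 18 diethyl (4E,4'E)-7,7'-[(2R,2'S)-6,6'-bis(methoxymethoxy)-2,2',8,8'-tetramethyl-5,5'-bichroman-2,2'-diyl]bis(4-methylhept-4-enoate), via bis(ketene acetal) 17 (not isolated)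
Conditions: MeC(OEt)3 (excess), EtCO2H (cat.), 140 °C, EtOH distilled off
Reagents that add atoms: triethyl orthoacetate, CCOC(C)(OCC)OCC
Why: Johnson–Claisen (orthoester Claisen) rearrangement through a chair transition state with the chain equatorial gives the E-trisubstituted olefins and adds the two-carbon ester unit, erasing the carbinol centres.

**Step 13**
Reactants: 18 diethyl (4E,4'E)-7,7'-[(2R,2'S)-6,6'-bis(methoxymethoxy)-2,2',8,8'-tetramethyl-5,5'-bichroman-2,2'-diyl]bis(4-methylhept-4-enoate)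
Product: 19 (4E,4'E)-7,7'-[(2R,2'S)-6,6'-bis(methoxymethoxy)-2,2',8,8'-tetramethyl-5,5'-bichroman-2,2'-diyl]bis(4-methylhept-4-en-1-ol)
Conditions: LiAlH4, THF, 0 °C; then H2O
Reagents that add atoms: none
Why: Hydride reduction of the esters does not touch the isolated trisubstituted olefins.

**Step 14**
Reactants: 19 (4E,4'E)-7,7'-[(2R,2'S)-6,6'-bis(methoxymethoxy)-2,2',8,8'-tetramethyl-5,5'-bichroman-2,2'-diyl]bis(4-methylhept-4-en-1-ol)
Product: 20 (4E,4'E)-7,7'-[(2R,2'S)-6,6'-bis(methoxymethoxy)-2,2',8,8'-tetramethyl-5,5'-bichroman-2,2'-diyl]bis(4-methylhept-4-enal)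
Conditions: Dess–Martin periodinane, CH2Cl2, 0 °C to rt
Reagents that add atoms: none
Why: Dess–Martin oxidation gives the aldehydes without migration or isomerisation of the γ,δ-olefins.

**Step 15**
Reactants: 20 (4E,4'E)-7,7'-[(2R,2'S)-6,6'-bis(methoxymethoxy)-2,2',8,8'-tetramethyl-5,5'-bichroman-2,2'-diyl]bis(4-methylhept-4-enal)
Product: 21 diethyl (2Z,2'Z,6E,6'E)-9,9'-[(2R,2'S)-6,6'-bis(methoxymethoxy)-2,2',8,8'-tetramethyl-5,5'-bichroman-2,2'-diyl]bis(2,6-dimethylnona-2,6-dienoate)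
Conditions: (CF3CH2O)2P(O)CH(CH3)CO2Et, KN(SiMe3)2, 18-crown-6, THF, −78 °C
Reagents that add atoms: ethyl 2-[bis(2,2,2-trifluoroethoxy)phosphoryl]propanoate, CCOC(=O)C(C)P(=O)(OCC(F)(F)F)OCC(F)(F)F
Why: Still–Gennari variant of the Horner–Wadsworth–Emmons olefination; the electron-poor phosphonate with a dissociated potassium counter-ion eliminates under kinetic control and gives the Z-2-methyl enoates.

**Step 16**
Reactants: 21 diethyl (2Z,2'Z,6E,6'E)-9,9'-[(2R,2'S)-6,6'-bis(methoxymethoxy)-2,2',8,8'-tetramethyl-5,5'-bichroman-2,2'-diyl]bis(2,6-dimethylnona-2,6-dienoate)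
Product: 22 diethyl (2Z,2'Z,6E,6'E)-9,9'-[(2R,2'S)-6,6'-dihydroxy-2,2',8,8'-tetramethyl-5,5'-bichroman-2,2'-diyl]bis(2,6-dimethylnona-2,6-dienoate)
Conditions: HCl (about 0.5 M in EtOH), THF, 40 °C
Reagents that add atoms: none
Why: Acid-catalysed transacetalisation of the methoxymethyl ethers in ethanol frees both phenols under conditions too mild to protonate the trisubstituted olefins, isomerise the enoates or open the chroman rings (ethanol matches the ethyl esters).

**Step 17**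
Reactants: 22 diethyl (2Z,2'Z,6E,6'E)-9,9'-[(2R,2'S)-6,6'-dihydroxy-2,2',8,8'-tetramethyl-5,5'-bichroman-2,2'-diyl]bis(2,6-dimethylnona-2,6-dienoate)
Product: 24 (2Z,2'Z,6E,6'E)-9,9'-[(2R,2'S)-6,6'-dihydroxy-2,2',8,8'-tetramethyl-5,5'-bichroman-2,2'-diyl]bis(2,6-dimethylnona-2,6-dienoic acid) (CNP0282703.1), via dilithium dicarboxylate 23 (not isolated)
Conditions: LiOH, THF/EtOH/H2O, 40 °C, degassed; then 1 M HCl to pH 3
Reagents that add atoms: lithium hydroxide, [Li+].[OH-]
Why: Saponification by acyl–oxygen cleavage cannot deconjugate or isomerise the Z-enoates at this temperature, and air is excluded to protect the biphenol; no stereocentre is touched.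

**Compound list**
1 | 1-(2-hydroxy-3-methylphenyl)ethanone | CC(=O)c1cccc(C)c1O | starting material
2 | potassium 3-acetyl-4-hydroxy-5-methylphenyl sulfate | CC(=O)c1cc(OS(=O)(=O)[O-])cc(C)c1O.[K+] | intermediate (not isolated)
3 | 1-(2,5-dihydroxy-3-methylphenyl)ethanone | CC(=O)c1cc(O)cc(C)c1O | intermediate
4 | ethyl levulinate | CCOC(=O)CCC(C)=O | starting material
5 | ethyl (E)-6-(2,5-dihydroxy-3-methylphenyl)-4-methyl-6-oxohex-4-enoate | CCOC(=O)CC/C(C)=C/C(=O)c1cc(O)cc(C)c1O | intermediate (not isolated)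
6 | rac-ethyl 3-(6-hydroxy-2,8-dimethyl-4-oxochroman-2-yl)propanoate | CCOC(=O)CCC1(C)CC(=O)c2cc(O)cc(C)c2O1 | intermediate
7 | rac-ethyl 3-(6-hydroxy-2,8-dimethylchroman-2-yl)propanoate | CCOC(=O)CCC1(C)CCc2cc(O)cc(C)c2O1 | intermediate
8 | rac-ethyl 3-(5-bromo-6-hydroxy-2,8-dimethylchroman-2-yl)propanoate | CCOC(=O)CCC1(C)CCc2c(Br)c(O)cc(C)c2O1 | intermediate
9 | rac-ethyl 3-[5-bromo-6-(methoxymethoxy)-2,8-dimethylchroman-2-yl]propanoate | CCOC(=O)CCC1(C)CCc2c(Br)c(OCOC)cc(C)c2O1 | intermediate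
10 | ethyl 3-[(2R)-5-bromo-6-(methoxymethoxy)-2,8-dimethylchroman-2-yl]propanoate | CCOC(=O)CC[C@@]1(C)CCc2c(Br)c(OCOC)cc(C)c2O1 | intermediate
11 | ethyl 3-[(2S)-5-bromo-6-(methoxymethoxy)-2,8-dimethylchroman-2-yl]propanoate | CCOC(=O)CC[C@]1(C)CCc2c(Br)c(OCOC)cc(C)c2O1 | intermediate
12 | ethyl 3-[(2S)-6-(methoxymethoxy)-2,8-dimethyl-5-(4,4,5,5-tetramethyl-1,3,2-dioxaborolan-2-yl)chroman-2-yl]propanoate | CCOC(=O)CC[C@]1(C)CCc2c(B3OC(C)(C)C(C)(C)O3)c(OCOC)cc(C)c2O1 | intermediate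
13 | diethyl 3,3'-[(2R,2'S)-6,6'-bis(methoxymethoxy)-2,2',8,8'-tetramethyl-5,5'-bichroman-2,2'-diyl]dipropanoate | CCOC(=O)CC[C@@]1(C)CCc2c(c(C)cc(OCOC)c2-c2c(OCOC)cc(C)c3c2CC[C@@](C)(CCC(=O)OCC)O3)O1 | intermediate
14 | 3,3'-[(2R,2'S)-6,6'-bis(methoxymethoxy)-2,2',8,8'-tetramethyl-5,5'-bichroman-2,2'-diyl]di(propan-1-ol) | OCCC[C@@]1(C)CCc2c(c(C)cc(OCOC)c2-c2c(OCOC)cc(C)c3c2CC[C@@](C)(CCCO)O3)O1 | intermediate
15 | 3,3'-[(2R,2'S)-6,6'-bis(methoxymethoxy)-2,2',8,8'-tetramethyl-5,5'-bichroman-2,2'-diyl]dipropanal | O=CCC[C@@]1(C)CCc2c(c(C)cc(OCOC)c2-c2c(OCOC)cc(C)c3c2CC[C@@](C)(CCC=O)O3)O1 | intermediate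
16 | 5,5'-[(2R,2'S)-6,6'-bis(methoxymethoxy)-2,2',8,8'-tetramethyl-5,5'-bichroman-2,2'-diyl]bis(2-methylpent-1-en-3-ol), carbinol epimers | C=C(C)C(O)CC[C@@]1(C)CCc2c(c(C)cc(OCOC)c2-c2c(OCOC)cc(C)c3c2CC[C@@](C)(CCC(O)C(C)=C)O3)O1 | intermediate
17 | bis(1-ethoxyvinyl) ether of 16 (bis ketene acetal) | C=C(C)C(OC(=C)OCC)CC[C@@]1(C)CCc2c(c(C)cc(OCOC)c2-c2c(OCOC)cc(C)c3c2CC[C@@](C)(CCC(OC(=C)OCC)C(C)=C)O3)O1 | intermediate (not isolated)
18 | diethyl (4E,4'E)-7,7'-[(2R,2'S)-6,6'-bis(methoxymethoxy)-2,2',8,8'-tetramethyl-5,5'-bichroman-2,2'-diyl]bis(4-methylhept-4-enoate) | CCOC(=O)CC/C(C)=C/CC[C@@]1(C)CCc2c(c(C)cc(OCOC)c2-c2c(OCOC)cc(C)c3c2CC[C@@](C)(CC/C=C(\C)CCC(=O)OCC)O3)O1 | intermediate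
19 | (4E,4'E)-7,7'-[(2R,2'S)-6,6'-bis(methoxymethoxy)-2,2',8,8'-tetramethyl-5,5'-bichroman-2,2'-diyl]bis(4-methylhept-4-en-1-ol) | OCCC/C(C)=C/CC[C@@]1(C)CCc2c(c(C)cc(OCOC)c2-c2c(OCOC)cc(C)c3c2CC[C@@](C)(CC/C=C(\C)CCCO)O3)O1 | intermediate
20 | (4E,4'E)-7,7'-[(2R,2'S)-6,6'-bis(methoxymethoxy)-2,2',8,8'-tetramethyl-5,5'-bichroman-2,2'-diyl]bis(4-methylhept-4-enal) | O=CCC/C(C)=C/CC[C@@]1(C)CCc2c(c(C)cc(OCOC)c2-c2c(OCOC)cc(C)c3c2CC[C@@](C)(CC/C=C(\C)CCC=O)O3)O1 | intermediate
21 | diethyl (2Z,2'Z,6E,6'E)-9,9'-[(2R,2'S)-6,6'-bis(methoxymethoxy)-2,2',8,8'-tetramethyl-5,5'-bichroman-2,2'-diyl]bis(2,6-dimethylnona-2,6-dienoate) | C/C(=C/CC/C(C)=C/CC[C@@]1(C)CCc2c(c(C)cc(OCOC)c2-c2c(OCOC)cc(C)c3c2CC[C@@](C)(CC/C=C(\C)CC/C=C(/C)C(=O)OCC)O3)O1)C(=O)OCC | intermediate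
22 | diethyl (2Z,2'Z,6E,6'E)-9,9'-[(2R,2'S)-6,6'-dihydroxy-2,2',8,8'-tetramethyl-5,5'-bichroman-2,2'-diyl]bis(2,6-dimethylnona-2,6-dienoate) | C/C(=C/CC/C(C)=C/CC[C@@]1(C)CCc2c(c(C)cc(O)c2-c2c(O)cc(C)c3c2CC[C@@](C)(CC/C=C(\C)CC/C=C(/C)C(=O)OCC)O3)O1)C(=O)OCC | intermediate
23 | dilithium salt of 24 (dicarboxylate) | C/C(=C/CC/C(C)=C/CC[C@@]1(C)CCc2c(c(C)cc(O)c2-c2c(O)cc(C)c3c2CC[C@@](C)(CC/C=C(\C)CC/C=C(/C)C(=O)[O-])O3)O1)C(=O)[O-].[Li+].[Li+] | intermediate (not isolated)
24 | (2Z,2'Z,6E,6'E)-9,9'-[(2R,2'S)-6,6'-dihydroxy-2,2',8,8'-tetramethyl-5,5'-bichroman-2,2'-diyl]bis(2,6-dimethylnona-2,6-dienoic acid) | C/C(=C/CC/C(C)=C/CC[C@@]1(C)CCc2c(c(C)cc(O)c2-c2c(O)cc(C)c3c2CC[C@@](C)(CC/C=C(\C)CC/C=C(/C)C(=O)O)O3)O1)C(=O)O | target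

**Totals**
Total step count: 17. Longest linear sequence: 17 steps (1 → 3 → 6 → 7 → 8 → 9 → 11 → 12 → 13 → … → 24); the coupling partner 10 leaves the same line after step 6.

**Three steps most likely to fail**

Step 4 (C5 against C7 bromination). If NBS gives the 7-bromo isomer or mixtures, the fallback sets out from chromanone 6 and uses the C4 ketone as a directing group. The phenol is acetylated (Ac2O, pyridine) to rac-ethyl 3-(6-acetoxy-2,8-dimethyl-4-oxochroman-2-yl)propanoate F1. Carbonyl-directed C–H bromination (Pd(OAc)2 cat., NBS, CF3SO3H, 1,2-dichloroethane, 60 °C) can only reach the C5–H peri to the ketone and gives rac-ethyl 3-(6-acetoxy-5-bromo-2,8-dimethyl-4-oxochroman-2-yl)propanoate F2. Ionic hydrogenation (Et3SiH, CF3CO2H, 50 °C) removes the ketone to give rac-ethyl 3-(6-acetoxy-5-bromo-2,8-dimethylchroman-2-yl)propanoate F3, and K2CO3 in EtOH cleaves the acetate to come back at 8.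

Step 6 (resolution). If no workable preparative separation is found, the fallback sets out from 9 and resolves by salt crystallisation. Saponification (LiOH, THF/H2O, then cold aq citric acid) gives rac-3-[5-bromo-6-(methoxymethoxy)-2,8-dimethylchroman-2-yl]propanoic acid F4. Crystallisation with 0.5 equiv of (R)-1-phenylethylamine gives the less soluble salt, written here as (R)-1-phenylethylammonium 3-[(2R)-5-bromo-6-(methoxymethoxy)-2,8-dimethylchroman-2-yl]propanoate F5; which acid enantiomer it carries has to be found by experiment. The acid from the mother liquor with (S)-1-phenylethylamine gives the mirror-image salt (S)-1-phenylethylammonium 3-[(2S)-5-bromo-6-(methoxymethoxy)-2,8-dimethylchroman-2-yl]propanoate F6. Cold aq citric acid frees 3-[(2R)-5-bromo-6-(methoxymethoxy)-2,8-dimethylchroman-2-yl]propanoic acid F7 and 3-[(2S)-5-bromo-6-(methoxymethoxy)-2,8-dimethylchroman-2-yl]propanoic acid F8, and re-esterification (EtI, K2CO3, DMF) comes back at 10 and 11.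

Step 8 (tetra-ortho-substituted Suzuki coupling). If the hindered boronate protodeboronates or does not transmetalate, the fallback sets out from 11 and replaces boron by zinc. Magnesium insertion in the presence of LiCl and ZnCl2 (Mg turnings, THF, 25 °C; the ester is tolerated) gives {(2S)-2-(3-ethoxy-3-oxopropyl)-6-(methoxymethoxy)-2,8-dimethylchroman-5-yl}zinc chloride F9. Negishi coupling of F9 with 10 (Pd(OAc)2, RuPhos, THF/NMP, 70 °C) needs no base and has no protodeboronation pathway, and comes back at 13.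

**Further compounds**
F1 | step 4 | rac-ethyl 3-(6-acetoxy-2,8-dimethyl-4-oxochroman-2-yl)propanoate | CCOC(=O)CCC1(C)CC(=O)c2cc(OC(C)=O)cc(C)c2O1
F2 | step 4 | rac-ethyl 3-(6-acetoxy-5-bromo-2,8-dimethyl-4-oxochroman-2-yl)propanoate | CCOC(=O)CCC1(C)CC(=O)c2c(Br)c(OC(C)=O)cc(C)c2O1
F3 | step 4 | rac-ethyl 3-(6-acetoxy-5-bromo-2,8-dimethylchroman-2-yl)propanoate | CCOC(=O)CCC1(C)CCc2c(Br)c(OC(C)=O)cc(C)c2O1
F4 | step 6 | rac-3-[5-bromo-6-(methoxymethoxy)-2,8-dimethylchroman-2-yl]propanoic acid | OC(=O)CCC1(C)CCc2c(Br)c(OCOC)cc(C)c2O1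
F5 | step 6 | (R)-1-phenylethylammonium 3-[(2R)-5-bromo-6-(methoxymethoxy)-2,8-dimethylchroman-2-yl]propanoate | C[C@@H]([NH3+])c1ccccc1.[O-]C(=O)CC[C@@]1(C)CCc2c(Br)c(OCOC)cc(C)c2O1
F6 | step 6 | (S)-1-phenylethylammonium 3-[(2S)-5-bromo-6-(methoxymethoxy)-2,8-dimethylchroman-2-yl]propanoate | C[C@H]([NH3+])c1ccccc1.[O-]C(=O)CC[C@]1(C)CCc2c(Br)c(OCOC)cc(C)c2O1
F7 | step 6 | 3-[(2R)-5-bromo-6-(methoxymethoxy)-2,8-dimethylchroman-2-yl]propanoic acid | OC(=O)CC[C@@]1(C)CCc2c(Br)c(OCOC)cc(C)c2O1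
F8 | step 6 | 3-[(2S)-5-bromo-6-(methoxymethoxy)-2,8-dimethylchroman-2-yl]propanoic acid | OC(=O)CC[C@]1(C)CCc2c(Br)c(OCOC)cc(C)c2O1
F9 | step 8 | {(2S)-2-(3-ethoxy-3-oxopropyl)-6-(methoxymethoxy)-2,8-dimethylchroman-5-yl}zinc chloride | CCOC(=O)CC[C@]1(C)CCc2c([Zn]Cl)c(OCOC)cc(C)c2O1
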